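**Strategy.** The bicyclo[2.2.2]octene (C1/C4 bridgeheads, C2 ester, C3 aryl, C5=C6, C7 carbinol, C8 ketone) is cut where C6 stands γ to the C2 ester (C6–C1–C2–CO2Me). C6 is carried as a ketone that first sits on C2, inside the cyclopentanone C2–C3–C4–C5–C6 of bicyclo[3.2.1]octenedione 13. A triplet-sensitised oxa-di-π-methane 1,2-acyl shift moves C6 to C1, the β-carbon of the C8(=O)–C7=C1 alkoxy enone. The five-membered ring becomes the six-membered ring C1–C6 and a strained cyclopropane (C1–C2–C7) closes. Reductive opening of its C2–C7 bond releases the C8 ketone, the C7 ether and the C2 ester; triflation and a Heck reaction turn the C6 ketone into the dienoate.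

Key step: step 6

Remark: atom numbers in the Why lines are those of the bicyclo[2.2.2]octene given above.
Assumption: (2S,5S)-2,5-diphenylpyrrolidine is taken to screen the diene face that gives the aryl-bearing centre as drawn; if induction runs the other way, its enantiomer is used.
Assumption: the side-chain centre of the target is (S), opposite to natural danshensu, so the commercial (R)-acid salt is joined with inversion.

Step 1
Reactants: 1 1-(benzyloxy)propan-2-one; 2 (2S,5S)-2,5-diphenylpyrrolidine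
Product: 4 (Z)-3-(benzyloxy)-4-[(2S,5S)-2,5-diphenylpyrrolidin-1-yl]but-3-en-2-one, via dimethylamino enaminone 3 (not isolated)
Conditions: Me2NCH(OMe)2, 90 °C; then 2, AcOH (cat.), PhMe, 110 °C
Reagents that add atoms: N,N-dimethylformamide dimethyl acetal, COC(OC)N(C)C
Why: Enaminone formation at the benzyloxy-activated methylene followed by amine exchange on the vinylogous amide should install the C2-symmetric auxiliary; no stereocentre is formed.

Step 2
Reactants: 5 3,4-bis(benzyloxy)benzaldehyde; 6 dimethyl malonate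
Product: 7 dimethyl 2-[3,4-bis(benzyloxy)benzylidene]malonate
Conditions: piperidine (cat.), AcOH (cat.), PhMe, reflux, Dean–Stark
Reagents that add atoms: none
Why: Knoevenagel condensation should give the reactive alkylidene malonate, whose two equal esters make alkene geometry irrelevant.

Step 3
Reactants: 4 chiral enaminone; 7 alkylidene malonate
Product: 10 dimethyl (6R)-6-[3,4-bis(benzyloxy)phenyl]-3-(benzyloxy)-4-oxocyclohex-2-ene-1,1-dicarboxylate, via aminosiloxy diene 8 (not isolated), via Diels–Alder adduct 9 (not isolated)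
Conditions: KN(SiMe3)2, t-BuMe2SiCl, THF, −78 °C; then 7, PhMe, 25→60 °C; then HF (aq), MeCN, 0 °C
Reagents that add atoms: none
Why: Diels–Alder reaction of a Rawal-type 1-amino-3-siloxydiene, in which the CH2 terminus bonds to the benzylidene carbon and the amino terminus to the malonate carbon, the pyrrolidine screens one diene face with the aryl group exo to set the aryl-bearing centre (later C3), and HF then hydrolyses the silyl enol ether and eliminates the auxiliary to the enone.

Step 4
Reactants: 10 cyclohexenone diester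
Product: 11 dimethyl (5S,6R)-6-[3,4-bis(benzyloxy)phenyl]-3-(benzyloxy)-5-(2-tert-butoxy-2-oxoethyl)-4-oxocyclohex-2-ene-1,1-dicarboxylate (5,6-trans)
Conditions: LiN(i-Pr)2, THF, −78 °C; BrCH2CO2t-Bu, −78→−40 °C
Reagents that add atoms: tert-butyl bromoacetate, CC(C)(C)OC(=O)CBr
Why: Kinetic α′-enolate alkylation at the only enolisable position should place the acetate arm trans to the neighbouring aryl group.

Step 5
Reactants: 11 alkylated cyclohexenone
Product: 13 methyl 8-[3,4-bis(benzyloxy)phenyl]-3-(benzyloxy)-4,7-dioxobicyclo[3.2.1]oct-2-ene-1-carboxylate (aryl on the one-carbon bridge turned to the enone bridge), via tert-butyl β-keto ester 12 (not isolated)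
Conditions: LiN(i-Pr)2 (2.2 equiv), THF, −78→−20 °C; AcOH; then CF3CO2H, CH2Cl2, 0 °C→rt; then PhMe, 80 °C
Reagents that add atoms: none
Why: Dieckmann condensation of the tert-butyl ester enolate onto the malonate ester on its own ring face closes the cyclopentanone and fixes the quaternary centre C2 through the bridge, and acidolysis then decarboxylates only the enolisable β-keto acid because the bridgehead ester cannot form an enol.

Step 6
Reactants: 13 bicyclo[3.2.1]octenedione
Product: 14 methyl 3-[3,4-bis(benzyloxy)phenyl]-6-(benzyloxy)-5,7-dioxotricyclo[2.2.2.0(2,6)]octane-2-carboxylate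
Conditions: hν (300 nm), acetone (solvent and triplet sensitiser), degassed, rt
Reagents that add atoms: none
Why: Triplet energy transfer from acetone populates the rigid alkoxy-enone triplet of 13, whose β-carbon C1 adds to the neighbouring ketone carbon C6 held axially on C2 (3-exo closure to an oxycyclopropyl diradical); cleavage of the C2–C6 bond completes the 1,2-acyl shift and the C2/C7 diradical collapses to the cyclopropane. The closest known reaction type is the oxa-di-π-methane rearrangement of bridged β,γ-unsaturated ketones and its 4-acyl and 4-aryl cyclohexenone variants. The six-membered ring C1–C6 is closed by the acyl shift, which enlarges the cyclopentanone C2–C3–C4–C5–C6 by the atom C1, and the three-membered ring C1–C2–C7 is closed by radical recombination. The new centre C1 is fixed by the C4–C5–C6 tether, which can deliver C6 only to the enone face it already occupies, and the quaternary centres C2 and C7 are fixed by the fused cyclopropane, while C3 and C4 are untouched. The step needs the 1,2-shift to win over the singlet 1,3-acyl shift and α-cleavage, which sensitisation instead of direct excitation of the C6 ketone should secure, and ketone rather than ester migration, which the higher migratory aptitude of the acyl group should secure.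

Step 7
Reactants: 14 tricyclic diketone
Product: 15 methyl 3-[3,4-bis(benzyloxy)phenyl]-6-(benzyloxy)-5-oxo-7-(trifluoromethylsulfonyloxy)tricyclo[2.2.2.0(2,6)]oct-7-ene-2-carboxylate
Conditions: LiN(SiMe3)2, THF, −78 °C; PhNTf2, −78→0 °C
Reagents that add atoms: N-phenylbis(trifluoromethanesulfonimide), O=S(=O)(N(c1ccccc1)S(=O)(=O)C(F)(F)F)C(F)(F)F
Why: Enol triflate formation should be regiospecific because C5–H2 is the only enolisable position in 14 (C1 and C4 are bridgeheads, C2 and C7 carry no hydrogen), so only the C6 ketone reacts.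

Step 8
Reactants: 15 tricyclic enol triflate
Product: 17 methyl 3-[3,4-bis(benzyloxy)phenyl]-7-(benzyloxy)-8-oxo-6-(trifluoromethylsulfonyloxy)bicyclo[2.2.2]oct-5-ene-2-carboxylate (ester trans to aryl and syn to C5=C6; benzyloxy group turned to the C2–C3 bridge), via potassium enolate 16 (not isolated)
Conditions: SmI2 (2.2 equiv), t-BuOH (1.0 equiv), THF, −78 °C; then KOt-Bu (1.0 equiv), THF, −40 °C; then AcOH, −78 °C
Reagents that add atoms: none
Why: Reductive cyclopropyl ketone cleavage, in which the C8 ketyl breaks the C2–C7 bond aligned with its π orbital (C1–C7 lies in the nodal plane) to give the ester-stabilised C2 centre, then KOt-Bu equilibrates C2 to the trans ester while C7 stays planar in the enolate, and kinetic protonation of that enolate should occur from the C5=C6 bridge face because the C3 aryl group screens the other face.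

Step 9
Reactants: 18 sodium (R)-3-(3,4-dihydroxyphenyl)-2-hydroxypropanoate (danshensu sodium)
Product: 19 methyl (R)-3-(3,4-dihydroxyphenyl)-2-hydroxypropanoate
Conditions: AcCl, MeOH, 0 °C→rt
Reagents that add atoms: methanol, CO
Why: Fischer esterification with HCl generated in situ leaves the stereocentre untouched.

Step 10
Reactants: 19 methyl ester of danshensu
Product: 20 methyl (R)-3-[3,4-bis(benzyloxy)phenyl]-2-hydroxypropanoate
Conditions: BnBr (2.1 equiv), K2CO3, acetone, reflux
Reagents that add atoms: benzyl bromide, BrCc1ccccc1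
Why: Williamson ether synthesis should be selective for the two phenols, which alone are deprotonated by carbonate.

Step 11
Reactants: 20 bis-benzyl ether
Product: 21 methyl (S)-2-(acryloyloxy)-3-[3,4-bis(benzyloxy)phenyl]propanoate
Conditions: acrylic acid, PPh3, i-PrO2CN=NCO2i-Pr, THF, 0 °C→rt
Reagents that add atoms: acrylic acid, C=CC(=O)O
Why: Mitsunobu esterification of the α-hydroxy ester proceeds with inversion and so sets the (S) side-chain centre.

Step 12
Reactants: 17 bicyclic vinyl triflate; 21 acrylate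
Product: 22 penta-O-benzyl ether of 23
Conditions: Pd(OAc)2 (5 mol %), Bu4NCl, NaHCO3, DMF, 40 °C
Reagents that add atoms: none
Why: Mizoroki–Heck reaction of the vinyl triflate with the acrylate under ligand-free conditions should give the (E)-dienoate, and the mild hydrogencarbonate base spares the C7 and side-chain centres.

Step 13
Reactants: 22 protected target
Product: 23 CNP0304584.1
Conditions: BCl3, pentamethylbenzene, CH2Cl2, −78 °C; MeOH quench
Reagents that add atoms: none
Why: Lewis acid debenzylation with a non-basic cation scavenger should cleave the four aryl and the one alkyl benzyl ether without touching the esters, the dienoate or the α-ketol.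

**Compound list**

1 | 1-(benzyloxy)propan-2-one | CC(=O)COCc1ccccc1 | starting material
2 | (2S,5S)-2,5-diphenylpyrrolidine | N1[C@H](c2ccccc2)CC[C@H]1c1ccccc1 | starting material
3 | (Z)-3-(benzyloxy)-4-(dimethylamino)but-3-en-2-one | CC(=O)/C(OCc1ccccc1)=C/N(C)C | intermediate
4 | (Z)-3-(benzyloxy)-4-[(2S,5S)-2,5-diphenylpyrrolidin-1-yl]but-3-en-2-one | CC(=O)/C(OCc1ccccc1)=C/N1[C@H](c2ccccc2)CC[C@H]1c1ccccc1 | intermediate
5 | 3,4-bis(benzyloxy)benzaldehyde | O=Cc1ccc(OCc2ccccc2)c(OCc2ccccc2)c1 | starting material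
6 | dimethyl malonate | COC(=O)CC(=O)OC | starting material
7 | dimethyl 2-[3,4-bis(benzyloxy)benzylidene]malonate | COC(=O)C(=Cc1ccc(OCc2ccccc2)c(OCc2ccccc2)c1)C(=O)OC | intermediate
8 | 2-(benzyloxy)-3-(tert-butyldimethylsilyloxy)-1-[(2S,5S)-2,5-diphenylpyrrolidin-1-yl]buta-1,3-diene | C=C(O[Si](C)(C)C(C)(C)C)/C(OCc1ccccc1)=C/N1[C@H](c2ccccc2)CC[C@H]1c1ccccc1 | intermediate
9 | dimethyl 6-[3,4-bis(benzyloxy)phenyl]-3-(benzyloxy)-4-(tert-butyldimethylsilyloxy)-2-[(2S,5S)-2,5-diphenylpyrrolidin-1-yl]cyclohex-3-ene-1,1-dicarboxylate (amino-bearing centre not defined) | COC(=O)C1(C(=O)OC)C(N2[C@H](c3ccccc3)CC[C@H]2c2ccccc2)C(OCc2ccccc2)=C(O[Si](C)(C)C(C)(C)C)C[C@@H]1c1ccc(OCc2ccccc2)c(OCc2ccccc2)c1 | intermediate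
10 | dimethyl (6R)-6-[3,4-bis(benzyloxy)phenyl]-3-(benzyloxy)-4-oxocyclohex-2-ene-1,1-dicarboxylate | COC(=O)C1(C(=O)OC)C=C(OCc2ccccc2)C(=O)C[C@@H]1c1ccc(OCc2ccccc2)c(OCc2ccccc2)c1 | intermediate
11 | dimethyl (5S,6R)-6-[3,4-bis(benzyloxy)phenyl]-3-(benzyloxy)-5-(2-tert-butoxy-2-oxoethyl)-4-oxocyclohex-2-ene-1,1-dicarboxylate | COC(=O)C1(C(=O)OC)C=C(OCc2ccccc2)C(=O)[C@@H](CC(=O)OC(C)(C)C)[C@@H]1c1ccc(OCc2ccccc2)c(OCc2ccccc2)c1 | intermediate
12 | 6-tert-butyl 1-methyl 8-[3,4-bis(benzyloxy)phenyl]-3-(benzyloxy)-4,7-dioxobicyclo[3.2.1]oct-2-ene-1,6-dicarboxylate (C6 not defined) | COC(=O)[C@@]12C=C(OCc3ccccc3)C(=O)[C@@H](C(C(=O)OC(C)(C)C)C1=O)[C@@H]2c1ccc(OCc2ccccc2)c(OCc2ccccc2)c1 | intermediate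
13 | methyl 8-[3,4-bis(benzyloxy)phenyl]-3-(benzyloxy)-4,7-dioxobicyclo[3.2.1]oct-2-ene-1-carboxylate (aryl turned to the enone bridge) | COC(=O)[C@@]12C=C(OCc3ccccc3)C(=O)[C@@H](CC1=O)[C@@H]2c1ccc(OCc2ccccc2)c(OCc2ccccc2)c1 | intermediate
14 | methyl 3-[3,4-bis(benzyloxy)phenyl]-6-(benzyloxy)-5,7-dioxotricyclo[2.2.2.0(2,6)]octane-2-carboxylate | COC(=O)[C@]12[C@@H]3[C@@]1(OCc4ccccc4)C(=O)[C@@H](CC3=O)[C@@H]2c1ccc(OCc2ccccc2)c(OCc2ccccc2)c1 | intermediate
15 | methyl 3-[3,4-bis(benzyloxy)phenyl]-6-(benzyloxy)-5-oxo-7-(trifluoromethylsulfonyloxy)tricyclo[2.2.2.0(2,6)]oct-7-ene-2-carboxylate | COC(=O)[C@]12[C@@H]3[C@@]1(OCc4ccccc4)C(=O)[C@@H](C=C3OS(=O)(=O)C(F)(F)F)[C@@H]2c1ccc(OCc2ccccc2)c(OCc2ccccc2)c1 | intermediate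
16 | potassium enolate of 17 (C7=C8 enolate, ester at C2 trans to aryl) | [K+].COC(=O)[C@H]1[C@H]2C(OS(=O)(=O)C(F)(F)F)=C[C@H](C([O-])=C2OCc2ccccc2)[C@@H]1c1ccc(OCc2ccccc2)c(OCc2ccccc2)c1 | intermediate
17 | methyl 3-[3,4-bis(benzyloxy)phenyl]-7-(benzyloxy)-8-oxo-6-(trifluoromethylsulfonyloxy)bicyclo[2.2.2]oct-5-ene-2-carboxylate (relative configuration as in 23) | COC(=O)[C@H]1[C@H]2C(OS(=O)(=O)C(F)(F)F)=C[C@H](C(=O)[C@H]2OCc2ccccc2)[C@@H]1c1ccc(OCc2ccccc2)c(OCc2ccccc2)c1 | intermediate
18 | sodium (R)-3-(3,4-dihydroxyphenyl)-2-hydroxypropanoate | [Na+].[O-]C(=O)[C@H](O)Cc1ccc(O)c(O)c1 | starting material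
19 | methyl (R)-3-(3,4-dihydroxyphenyl)-2-hydroxypropanoate | COC(=O)[C@H](O)Cc1ccc(O)c(O)c1 | intermediate
20 | methyl (R)-3-[3,4-bis(benzyloxy)phenyl]-2-hydroxypropanoate | COC(=O)[C@H](O)Cc1ccc(OCc2ccccc2)c(OCc2ccccc2)c1 | intermediate
21 | methyl (S)-2-(acryloyloxy)-3-[3,4-bis(benzyloxy)phenyl]propanoate | COC(=O)[C@@H](OC(=O)C=C)Cc1ccc(OCc2ccccc2)c(OCc2ccccc2)c1 | intermediate
22 | penta-O-benzyl ether of 23 | COC(=O)[C@H]1[C@H]2C(/C=C/C(=O)O[C@@H](Cc3ccc(OCc4ccccc4)c(OCc4ccccc4)c3)C(=O)OC)=C[C@H](C(=O)[C@H]2OCc2ccccc2)[C@@H]1c1ccc(OCc2ccccc2)c(OCc2ccccc2)c1 | intermediate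
23 | methyl (1S,2R,3S,4S,7S)-3-(3,4-dihydroxyphenyl)-7-hydroxy-6-[(1E)-3-{[(2S)-3-(3,4-dihydroxyphenyl)-1-methoxy-1-oxopropan-2-yl]oxy}-3-oxoprop-1-en-1-yl]-8-oxobicyclo[2.2.2]oct-5-ene-2-carboxylate | COC(=O)[C@H]1[C@H]2C(/C=C/C(=O)O[C@@H](Cc3ccc(O)c(O)c3)C(=O)OC)=C[C@H](C(=O)[C@H]2O)[C@@H]1c1ccc(O)c(O)c1 | target

**Step count.** 13 steps in total. The longest linear sequence is 9 steps (steps 1, 3, 4, 5, 6, 7, 8, 12, 13).

**Steps most likely to fail**

Step 6. The triplet 1,2-acyl shift may lose to α-cleavage and the 1,3-acyl shift, or the enone triplet may decay without reacting. The fallback uses a ground-state radical chain instead of light and sets out from 13. Conjugate addition of PhSeH (from PhSeSePh and NaBH4) should give the β-(phenylselanyl) ketone F1. Bu3SnH with AIBN at high dilution should then generate the C1 radical, whose Dowd–Beckwith-type 1,2-acyl shift gives the bicyclo[2.2.2]octanedione F2. Equilibration of the ester centre with KOt-Bu, then kinetic enolisation of the C5 methylene with LiN(SiMe3)2 and trapping with PhNTf2, would return to 17.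

Step 8. Facial selectivity in the final enolate protonation may be poor, the ester centre may not equilibrate fully, or the triflate may be lost to alkoxide. The fallback separates the three events through an isolable enol ether and sets out from 15. Reduction with SmI2 and trapping of the C8 enolate with (i-Pr)3SiOTf and Et3N should give the silyl enol ether F3 as a mixture at C2. KOt-Bu in t-BuOH then equilibrates the ester centre to the trans isomer F4. Protodesilylation with HF·pyridine at −78 °C sets C7 and returns to 17.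

Step 3. Facial or exo/endo selectivity may be poor, or the addition may run stepwise, so that the aryl-bearing centre forms with low enantiomeric purity. The fallback moves stereocontrol from the diene to a catalyst; it sets out from 1 and 7 and returns at 10. Formylation of 1 (HCO2Me, NaOMe) and O-methylation should give the β-methoxy enone F5, and t-BuMe2SiOTf with Et3N the siloxy diene F6. Mukaiyama–Michael addition of F6 to 7, catalysed by the divalent copper complex Cu(t-Bu-box)(SbF6)2 (ligand enantiomer chosen for the required face), should give the open-chain adduct F7 after desilylation. DBU then closes the ring by addition–elimination to give 10.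

Further compounds
F1 | step 6 | methyl 8-[3,4-bis(benzyloxy)phenyl]-3-(benzyloxy)-4,7-dioxo-2-(phenylselanyl)bicyclo[3.2.1]octane-1-carboxylate (C2 and C3 not defined) | COC(=O)[C@@]12C([Se]c3ccccc3)C(OCc3ccccc3)C(=O)[C@@H](CC1=O)[C@@H]2c1ccc(OCc2ccccc2)c(OCc2ccccc2)c1
F2 | step 6 | methyl 3-[3,4-bis(benzyloxy)phenyl]-7-(benzyloxy)-6,8-dioxobicyclo[2.2.2]octane-2-carboxylate | COC(=O)[C@H]1[C@H]2C(=O)C[C@H](C(=O)[C@H]2OCc2ccccc2)[C@@H]1c1ccc(OCc2ccccc2)c(OCc2ccccc2)c1
F3 | step 8 | methyl 3-[3,4-bis(benzyloxy)phenyl]-7-(benzyloxy)-6-(trifluoromethylsulfonyloxy)-8-(triisopropylsilyloxy)bicyclo[2.2.2]octa-5,7-diene-2-carboxylate (C2 not defined) | COC(=O)C1[C@H]2C(OS(=O)(=O)C(F)(F)F)=C[C@H](C(O[Si](C(C)C)(C(C)C)C(C)C)=C2OCc2ccccc2)[C@@H]1c1ccc(OCc2ccccc2)c(OCc2ccccc2)c1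
F4 | step 8 | C2-trans isomer of F3 | COC(=O)[C@H]1[C@H]2C(OS(=O)(=O)C(F)(F)F)=C[C@H](C(O[Si](C(C)C)(C(C)C)C(C)C)=C2OCc2ccccc2)[C@@H]1c1ccc(OCc2ccccc2)c(OCc2ccccc2)c1
F5 | step 3 | (Z)-3-(benzyloxy)-4-methoxybut-3-en-2-one | CC(=O)/C(OCc1ccccc1)=C/OC
F6 | step 3 | 2-(benzyloxy)-3-(tert-butyldimethylsilyloxy)-1-methoxybuta-1,3-diene | C=C(O[Si](C)(C)C(C)(C)C)/C(OCc1ccccc1)=C/OC
F7 | step 3 | dimethyl 2-{1-[3,4-bis(benzyloxy)phenyl]-4-(benzyloxy)-5-methoxy-3-oxopent-4-en-1-yl}malonate | COC(=O)C(C(=O)OC)[C@H](CC(=O)/C(OCc1ccccc1)=C/OC)c1ccc(OCc2ccccc2)c(OCc2ccccc2)c1
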